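Everything rests on cutting ring A away from the O1–C2–C3–C4 chain of the chromanone at O1–C8a and C4–C4a. Ring A is delivered as a C4a≡C8a aryne and the chain as a 2-arylacrylic acid that already carries ring B. The aryne inserts into the acid C–OH bond, and the phenoxide so released closes ring C by oxa-Michael addition onto the methylene carbon, giving the isoflavanone core in one operation. The step exploits the ortho placing of ether oxygen O1 and acyl carbon C4 on ring A, and the C5 oxygen beside C4a, which polarises the aryne. The epimerisable C3 centre is set afterwards by dynamic kinetic resolution and reoxidation.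

Key step: step 9

Remark: C3 of a 5-oxygenated isoflavanone epimerises readily with base, so no basic reagent is used after step 11; chromanone numbering (O1, C2, C3, C4, C4a, C5–C8, C8a) is used throughout.

Step 1
Reactants: 1 2-methylresorcinol
Product: 2 1,3-bis(methoxymethoxy)-2-methylbenzene
Conditions: NaH, MOMCl, DMF, 0 °C to rt
Reagents that add atoms: chloromethyl methyl ether (MOMCl), COCCl
Why: Double Williamson O-alkylation of the bis-phenoxide (MOM acetal protection) should proceed cleanly, and MOM ethers tolerate the organolithium, borylation and fluoride steps ahead.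

Step 2
Reactants: 2 1,3-bis(methoxymethoxy)-2-methylbenzene
Product: 4 3,5-bis(methoxymethoxy)-4-methylphenol, via arylboronate 3 (not isolated)
Conditions: [Ir(OMe)(cod)]2 (cat.), dtbpy, B2pin2 (0.55 equiv), THF, 80 °C; then aq. H2O2, NaOH, 0 °C
Reagents that add atoms: bis(pinacolato)diboron, CC1(C)OB(OC1(C)C)B1OC(C)(C)C(C)(C)O1 (boron of 3 only); hydrogen peroxide, OO (phenol oxygen of 4)
Why: Iridium-catalysed aromatic C–H borylation is sterically governed and should functionalise only the single C–H with no ortho substituent, after which boronate oxidation gives the phenol.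

Step 3
Reactants: 4 3,5-bis(methoxymethoxy)-4-methylphenol
Product: 5 2-bromo-3,5-bis(methoxymethoxy)-4-methylphenol
Conditions: NBS (1.0 equiv), CH2Cl2, −78 to 0 °C
Reagents that add atoms: N-bromosuccinimide, O=C1CCC(=O)N1Br
Why: Electrophilic aromatic bromination can only occur at the two equivalent positions between OH and OMOM, and one equivalent of NBS at low temperature should stop at the monobromide.

Step 4
Reactants: 5 2-bromo-3,5-bis(methoxymethoxy)-4-methylphenol
Product: 8 3,5-bis(methoxymethoxy)-4-methyl-2-(trimethylsilyl)phenyl trifluoromethanesulfonate, via aryl silyl ether 6 (not isolated), via lithium silylphenoxide 7 (not isolated)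
Conditions: HMDS, THF, 70 °C, then evaporate; n-BuLi, THF, −100 °C; Tf2O, −100 °C to rt
Reagents that add atoms: hexamethyldisilazane, C[Si](C)(C)N[Si](C)(C)C; trifluoromethanesulfonic anhydride, O=S(=O)(OS(=O)(=O)C(F)(F)F)C(F)(F)F
Why: O-silylation followed by bromine–lithium exchange triggers a 1,3 O→C silyl shift (retro-Brook rearrangement) to the lithium 2-silylphenoxide, which Tf2O traps as the 2-silylaryl triflate, the standard fluoride-triggered aryne precursor.

Step 5
Reactants: 9 4,6-dibromobenzene-1,3-diol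
Product: 10 1,5-dibromo-2,4-bis(methoxymethoxy)benzene
Conditions: NaH, MOMCl, DMF, 0 °C to rt
Reagents that add atoms: chloromethyl methyl ether (MOMCl), COCCl
Why: Double Williamson O-alkylation (MOM protection) as in step 1 should give the bis-acetal, which also stabilises the ortho aryllithium of the next step by chelation.

Step 6
Reactants: 10 1,5-dibromo-2,4-bis(methoxymethoxy)benzene; 11 geranyl bromide
Product: 13 1-bromo-5-[(2E)-3,7-dimethylocta-2,6-dien-1-yl]-2,4-bis(methoxymethoxy)benzene, via aryllithium 12 (not isolated)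
Conditions: n-BuLi (1.0 equiv), THF, −78 °C; CuBr·SMe2 (cat.), 11, −78 to 0 °C
Reagents that add atoms: none
Why: One equivalent of n-BuLi should exchange a single bromine, and copper-catalysed SN2 allylation of the aryllithium with geranyl bromide should give the linear arene with the E alkene of 11 retained.

Step 7
Reactants: 13 1-bromo-5-[(2E)-3,7-dimethylocta-2,6-dien-1-yl]-2,4-bis(methoxymethoxy)benzene; 14 ethyl 2-bromoprop-2-enoate
Product: 16 ethyl 2-{5-[(2E)-3,7-dimethylocta-2,6-dien-1-yl]-2,4-bis(methoxymethoxy)phenyl}prop-2-enoate, via arylzinc chloride 15 (not isolated)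
Conditions: n-BuLi, THF, −78 °C; ZnCl2; Pd(PPh3)4 (cat.), 14, 0 °C to rt
Reagents that add atoms: none
Why: Bromine–lithium exchange, transmetalation to zinc and Negishi coupling at the vinylic C–Br bond of 14 should give the 2-arylacrylate, since arylzinc halides tolerate the ester and do not add in conjugate fashion.

Step 8
Reactants: 16 ethyl 2-{5-[(2E)-3,7-dimethylocta-2,6-dien-1-yl]-2,4-bis(methoxymethoxy)phenyl}prop-2-enoate
Product: 17 2-{5-[(2E)-3,7-dimethylocta-2,6-dien-1-yl]-2,4-bis(methoxymethoxy)phenyl}prop-2-enoic acid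
Conditions: LiOH·H2O, THF/H2O, rt; then 1 M HCl to pH 4, 0 °C
Reagents that add atoms: lithium hydroxide, [Li+].[OH-]
Why: Saponification in aqueous THF (no alcohol cosolvent, to avoid alkoxide conjugate addition) and cold acidification should liberate the acid without touching the MOM acetals.

Step 9
Reactants: 8 3,5-bis(methoxymethoxy)-4-methyl-2-(trimethylsilyl)phenyl trifluoromethanesulfonate; 17 2-{5-[(2E)-3,7-dimethylocta-2,6-dien-1-yl]-2,4-bis(methoxymethoxy)phenyl}prop-2-enoic acid
Product: 20 rac-3-{5-[(2E)-3,7-dimethylocta-2,6-dien-1-yl]-2,4-bis(methoxymethoxy)phenyl}-5,7-bis(methoxymethoxy)-6-methyl-2,3-dihydro-4H-chromen-4-one, via aryne 18 (not isolated), via hydroxyaryl vinyl ketone 19 (not isolated)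
Conditions: 8 (1.3 equiv), CsF (4 equiv), THF, 125 °C, sealed tube
Reagents that add atoms: none
Why: CsF unmasks aryne 18 and turns 17 into its caesium carboxylate, whose oxygen adds to the aryne carbon remote from the OMOM group (future C8a); the aryl anion left at future C4a attacks the ester carbonyl and the strained four-membered adduct opens, so the aryne has formally inserted into the acid C–OH bond to give the phenoxide of 19 with O1–C8a and C4–C4a both made. The closest known reaction type is the intermolecular C–O insertion of arynes into carboxylic acids, which with α,β-unsaturated acids is known to run on to 4-chromanones. Ring C then closes by 6-endo-trig oxa-Michael addition of the phenoxide oxygen to the methylene carbon of the 1-arylvinyl ketone (O1–C2). The C3 stereocenter arises from uncontrolled protonation of the resulting enolate, which is accepted because C3 is epimerisable and is set in step 10. The step needs regioselective addition to the unsymmetrical aryne, secured by the 3-alkoxy (OMOM) substituent that directs nucleophiles to the meta aryne carbon and places the acyl group beside itself, and it needs acyl transfer to outrun protonation of the aryl anion, which the high temperature in THF favours.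

Step 10
Reactants: 20 rac-3-{5-[(2E)-3,7-dimethylocta-2,6-dien-1-yl]-2,4-bis(methoxymethoxy)phenyl}-5,7-bis(methoxymethoxy)-6-methyl-2,3-dihydro-4H-chromen-4-one
Product: 21 (3R,4R)-3-{5-[(2E)-3,7-dimethylocta-2,6-dien-1-yl]-2,4-bis(methoxymethoxy)phenyl}-5,7-bis(methoxymethoxy)-6-methyl-3,4-dihydro-2H-chromen-4-ol (cis)
Conditions: RuCl(p-cymene)[(R,R)-TsDPEN] (cat.), HCO2H/Et3N (5:2), EtOAc, 40 °C
Reagents that add atoms: none
Why: Noyori asymmetric transfer hydrogenation under dynamic kinetic resolution: C3 epimerises through the enol in the amine-containing medium while the (R,R)-catalyst, by the usual model for aryl ketones, should deliver hydride to C4 to give the 4R carbinol, faster on the 3R ketone and anti to the C3 aryl group, so the cis-(3R,4R) alcohol should result with both centres under catalyst control.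

Step 11
Reactants: 21 (3R,4R)-3-{5-[(2E)-3,7-dimethylocta-2,6-dien-1-yl]-2,4-bis(methoxymethoxy)phenyl}-5,7-bis(methoxymethoxy)-6-methyl-3,4-dihydro-2H-chromen-4-ol
Product: 22 (3R)-3-{5-[(2E)-3,7-dimethylocta-2,6-dien-1-yl]-2,4-bis(methoxymethoxy)phenyl}-5,7-bis(methoxymethoxy)-6-methyl-2,3-dihydro-4H-chromen-4-one
Conditions: Dess–Martin periodinane, CH2Cl2, 0 °C to rt
Reagents that add atoms: none
Why: Dess–Martin oxidation returns the C4 ketone under non-basic, weakly acidic conditions, so the C3 centre set in step 10 should be retained and the alkenes and MOM acetals left untouched.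

Step 12
Reactants: 22 (3R)-3-{5-[(2E)-3,7-dimethylocta-2,6-dien-1-yl]-2,4-bis(methoxymethoxy)phenyl}-5,7-bis(methoxymethoxy)-6-methyl-2,3-dihydro-4H-chromen-4-one
Product: 23 (3R)-3-{5-[(2E)-3,7-dimethylocta-2,6-dien-1-yl]-2,4-dihydroxyphenyl}-5,7-dihydroxy-6-methyl-2,3-dihydro-4H-chromen-4-one
Conditions: HCl (0.3 M) in MeOH/THF, 0 °C to rt, stopped at full conversion
Reagents that add atoms: none
Why: Acid-catalysed transacetalisation of the four aryl MOM ethers with methanol (acetal cleavage) at or below room temperature should release the phenols, the mild non-basic medium being chosen to spare the C3 centre and the geranyl alkenes.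

Compound list

1 | 2-methylresorcinol | Cc1c(O)cccc1O | starting material
2 | 1,3-bis(methoxymethoxy)-2-methylbenzene | COCOc1cccc(OCOC)c1C | intermediate
3 | 2-[3,5-bis(methoxymethoxy)-4-methylphenyl]-4,4,5,5-tetramethyl-1,3,2-dioxaborolane | COCOc1cc(B2OC(C)(C)C(C)(C)O2)cc(OCOC)c1C | intermediate
4 | 3,5-bis(methoxymethoxy)-4-methylphenol | COCOc1cc(O)cc(OCOC)c1C | intermediate
5 | 2-bromo-3,5-bis(methoxymethoxy)-4-methylphenol | COCOc1cc(O)c(Br)c(OCOC)c1C | intermediate
6 | [2-bromo-3,5-bis(methoxymethoxy)-4-methylphenoxy]trimethylsilane | COCOc1cc(O[Si](C)(C)C)c(Br)c(OCOC)c1C | intermediate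
7 | lithium 3,5-bis(methoxymethoxy)-4-methyl-2-(trimethylsilyl)phenoxide | COCOc1cc([O-])c([Si](C)(C)C)c(OCOC)c1C.[Li+] | intermediate
8 | 3,5-bis(methoxymethoxy)-4-methyl-2-(trimethylsilyl)phenyl trifluoromethanesulfonate | COCOc1cc(OS(=O)(=O)C(F)(F)F)c([Si](C)(C)C)c(OCOC)c1C | intermediate
9 | 4,6-dibromobenzene-1,3-diol | Oc1cc(O)c(Br)cc1Br | starting material
10 | 1,5-dibromo-2,4-bis(methoxymethoxy)benzene | COCOc1cc(OCOC)c(Br)cc1Br | intermediate
11 | geranyl bromide, (2E)-1-bromo-3,7-dimethylocta-2,6-diene | CC(C)=CCC/C(C)=C/CBr | starting material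
12 | [5-bromo-2,4-bis(methoxymethoxy)phenyl]lithium | COCOc1cc(OCOC)c(Br)cc1[Li] | intermediate
13 | 1-bromo-5-[(2E)-3,7-dimethylocta-2,6-dien-1-yl]-2,4-bis(methoxymethoxy)benzene | CC(C)=CCC/C(C)=C/Cc1cc(Br)c(OCOC)cc1OCOC | intermediate
14 | ethyl 2-bromoprop-2-enoate | C=C(Br)C(=O)OCC | starting material
15 | {5-[(2E)-3,7-dimethylocta-2,6-dien-1-yl]-2,4-bis(methoxymethoxy)phenyl}zinc chloride | CC(C)=CCC/C(C)=C/Cc1cc([Zn]Cl)c(OCOC)cc1OCOC | intermediate
16 | ethyl 2-{5-[(2E)-3,7-dimethylocta-2,6-dien-1-yl]-2,4-bis(methoxymethoxy)phenyl}prop-2-enoate | CC(C)=CCC/C(C)=C/Cc1cc(C(=C)C(=O)OCC)c(OCOC)cc1OCOC | intermediate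
17 | 2-{5-[(2E)-3,7-dimethylocta-2,6-dien-1-yl]-2,4-bis(methoxymethoxy)phenyl}prop-2-enoic acid | CC(C)=CCC/C(C)=C/Cc1cc(C(=C)C(=O)O)c(OCOC)cc1OCOC | intermediate
18 | 3,5-bis(methoxymethoxy)-4-methylbenzyne (1,2-didehydro arene) | COCOC1=CC#CC(OCOC)=C1C | intermediate
19 | 2-{5-[(2E)-3,7-dimethylocta-2,6-dien-1-yl]-2,4-bis(methoxymethoxy)phenyl}-1-[6-hydroxy-2,4-bis(methoxymethoxy)-3-methylphenyl]prop-2-en-1-one | CC(C)=CCC/C(C)=C/Cc1cc(C(=C)C(=O)c2c(O)cc(OCOC)c(C)c2OCOC)c(OCOC)cc1OCOC | intermediate
20 | rac-3-{5-[(2E)-3,7-dimethylocta-2,6-dien-1-yl]-2,4-bis(methoxymethoxy)phenyl}-5,7-bis(methoxymethoxy)-6-methyl-2,3-dihydro-4H-chromen-4-one | CC(C)=CCC/C(C)=C/Cc1cc(C2COc3cc(OCOC)c(C)c(OCOC)c3C2=O)c(OCOC)cc1OCOC | intermediate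
21 | (3R,4R)-3-{5-[(2E)-3,7-dimethylocta-2,6-dien-1-yl]-2,4-bis(methoxymethoxy)phenyl}-5,7-bis(methoxymethoxy)-6-methyl-3,4-dihydro-2H-chromen-4-ol | CC(C)=CCC/C(C)=C/Cc1cc([C@@H]2COc3cc(OCOC)c(C)c(OCOC)c3[C@@H]2O)c(OCOC)cc1OCOC | intermediate
22 | (3R)-3-{5-[(2E)-3,7-dimethylocta-2,6-dien-1-yl]-2,4-bis(methoxymethoxy)phenyl}-5,7-bis(methoxymethoxy)-6-methyl-2,3-dihydro-4H-chromen-4-one | CC(C)=CCC/C(C)=C/Cc1cc([C@@H]2COc3cc(OCOC)c(C)c(OCOC)c3C2=O)c(OCOC)cc1OCOC | intermediate
23 | (3R)-3-{5-[(2E)-3,7-dimethylocta-2,6-dien-1-yl]-2,4-dihydroxyphenyl}-5,7-dihydroxy-6-methyl-2,3-dihydro-4H-chromen-4-one | CC(C)=CCC/C(C)=C/Cc1cc([C@@H]2COc3cc(O)c(C)c(O)c3C2=O)c(O)cc1O | target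

Total steps: 12. Longest linear sequence: 8 steps (steps 1–4 or 5–8, then 9–12).

Steps most likely to fail

Step 9. The aryl anion may be protonated before acyl transfer, so that only O-arylation of the acid occurs, and the product enolate may be arylated further by excess aryne at 125 °C. The fallback sets out from bromophenol 5 and acid 17 and makes the same two bonds in two operations. Esterification (EDC·HCl, DMAP, CH2Cl2) should give 2-bromo-3,5-bis(methoxymethoxy)-4-methylphenyl 2-{5-[(2E)-3,7-dimethylocta-2,6-dien-1-yl]-2,4-bis(methoxymethoxy)phenyl}prop-2-enoate F1. Treating it with n-BuLi in THF at −100 °C should trigger bromine–lithium exchange and an anionic Fries-type O→C acyl shift to the lithium phenoxide of 19. On warming this should close by oxa-Michael addition, and the route is rejoined at 20.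

Step 10. Hydride transfer to a ketone flanked by the peri OMOM group and the C3 aryl group may be sluggish, or C3 epimerisation may not keep pace with reduction, giving poor conversion and poor stereocontrol. The fallback sets out from 20 and replaces reduction/reoxidation by enantioselective protonation. LiHMDS and TMSCl in THF at −78 °C should give {[3-{5-[(2E)-3,7-dimethylocta-2,6-dien-1-yl]-2,4-bis(methoxymethoxy)phenyl}-5,7-bis(methoxymethoxy)-6-methyl-2H-chromen-4-yl]oxy}trimethylsilane F2. Protonating it with a catalytic chiral BINOL-derived N-triflyl thiophosphoramide and stoichiometric phenol in toluene, using the catalyst antipode that delivers the 3R ketone, rejoins the route at 22 and bypasses 21 and step 11.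

Step 12. Acid-mediated enolisation at C3 during acetal cleavage may erode the enantiomeric purity, and the freed ortho phenol may be pushed towards cyclisation onto the geranyl chain on prolonged exposure. The fallback sets out from racemic 20 and replaces asymmetric synthesis by resolution. The same MOM cleavage, with no configuration at stake, should give rac-3-{5-[(2E)-3,7-dimethylocta-2,6-dien-1-yl]-2,4-dihydroxyphenyl}-5,7-dihydroxy-6-methyl-2,3-dihydro-4H-chromen-4-one F3. Preparative chromatography on a chiral stationary phase (SFC, neutral eluent) should then deliver 23, where the route is rejoined. The separated (3S)-3-{5-[(2E)-3,7-dimethylocta-2,6-dien-1-yl]-2,4-dihydroxyphenyl}-5,7-dihydroxy-6-methyl-2,3-dihydro-4H-chromen-4-one F4 can be re-racemised with catalytic Et3N and recycled.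

Further compounds

F1 | step 9 | 2-bromo-3,5-bis(methoxymethoxy)-4-methylphenyl 2-{5-[(2E)-3,7-dimethylocta-2,6-dien-1-yl]-2,4-bis(methoxymethoxy)phenyl}prop-2-enoate | CC(C)=CCC/C(C)=C/Cc1cc(C(=C)C(=O)Oc2cc(OCOC)c(C)c(OCOC)c2Br)c(OCOC)cc1OCOC
F2 | step 10 | {[3-{5-[(2E)-3,7-dimethylocta-2,6-dien-1-yl]-2,4-bis(methoxymethoxy)phenyl}-5,7-bis(methoxymethoxy)-6-methyl-2H-chromen-4-yl]oxy}trimethylsilane | CC(C)=CCC/C(C)=C/Cc1cc(C2=C(O[Si](C)(C)C)c3c(OCOC)c(C)c(OCOC)cc3OC2)c(OCOC)cc1OCOC
F3 | step 12 | rac-3-{5-[(2E)-3,7-dimethylocta-2,6-dien-1-yl]-2,4-dihydroxyphenyl}-5,7-dihydroxy-6-methyl-2,3-dihydro-4H-chromen-4-one | CC(C)=CCC/C(C)=C/Cc1cc(C2COc3cc(O)c(C)c(O)c3C2=O)c(O)cc1O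
F4 | step 12 | (3S)-3-{5-[(2E)-3,7-dimethylocta-2,6-dien-1-yl]-2,4-dihydroxyphenyl}-5,7-dihydroxy-6-methyl-2,3-dihydro-4H-chromen-4-one | CC(C)=CCC/C(C)=C/Cc1cc([C@H]2COc3cc(O)c(C)c(O)c3C2=O)c(O)cc1O
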